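## Structural features

The target is a flavan: a benzene ring A fused to a dihydropyran ring C (O1, C2, C3, C4, C4a, C8a), with a 4-hydroxyphenyl ring B on C2. Ring A is a fully differentiated phloroglucinol: C5 carries a free hydroxyl, C7 a methoxy group, C8 a 3-methylbut-2-enyl (prenyl) group, C8a the ring oxygen O1, and only C6 is unsubstituted. The two stereocentres, C2 (S, a benzylic ether carbon) and C4 (R, a benzylic carbinol), are 1,3-related across the C3 methylene. The aryl group and the hydroxyl lie on opposite faces of ring C (2,4-trans, aryl equatorial, hydroxyl pseudo-axial). The C4 hydroxyl sits on a 2,4,6-trioxygenated benzylic carbon and ionises under acid (elimination to the flav-3-ene, attack by C6 of a second molecule, epimerisation). The prenyl alkene forbids hydrogenolysis and strong acid, the phenols at C5 and C4' are oxidised in basic aerated solution, and the 4'-hydroxyl para to C2 weakens the C2–O1 bond. The real difficulty is threefold: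
- the trans relationship is the one that hydride reagents do not give on a flavanone (axial attack leads to 2,4-cis);
- C2 is configurationally labile at the flavanone oxidation level;
- ring C must close through the oxygen next to the prenyl-bearing carbon, although in an open-chain precursor the two ortho oxygens (future O1 and future C5–OH) are almost indistinguishable, so 8-prenyl and 6-prenyl skeletons compete.

The key step exploits exactly this lability. With C4 as a ketone, O1–C2 is a β-aryloxy ketone bond that opens and closes reversibly, so the regiochemistry of ring closure and the configuration at C2 can be left open until the moment C4 is reduced.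

## Logic of the disconnections

**9 to 5.** The C4–H bond and the O1–C2 bond of 9 are cut together. Removing the hydride at C4 gives 8, and opening the β-aryloxy ketone of 8 between O1 and C2 gives 5, which has no ring C and no stereocentre. The reason for cutting here is that 8 cannot be held as a single isomer anyway: under mild base it opens to 5 and closes again to 6, 7 and 8. The gain is large: both stereocentres, ring C and the choice between the two ortho oxygens all vanish, and 5 needs no protecting group. The demand on the forward step is a reducing catalyst that takes 8 alone out of the equilibrating pool and delivers hydride to the C4 face that small reagents avoid; this is asked of a ketoreductase. In one sentence: a flavanone 4-reductase-type ketoreductase turns 5, by way of its equilibrating ring-closed forms, into 9.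

**5 to 3 and 4.** The Cα=Cβ double bond of the enone in 5 (the future C3–C2 bond of ring C) is cut by a retro-aldol condensation into 3 and 4. This is the only carbon–carbon bond between the ring A and ring B halves, and both pieces are simple aromatics. The demand on the forward step is a crossed aldol condensation that tolerates three free phenols, or that is followed by a deprotection mild enough for the prenyl group.

**3 to 1 and 2.** The bond between the ring carbon that becomes C8 and the allylic CH2 is cut, giving 1 and 2. The two free ring positions of 1 are related by symmetry, so the alkylation poses no regiochemical question; the question of which oxygen later closes ring C is deliberately handed to the key step. The demand is C-alkylation over O-alkylation and mono- over bis-alkylation.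

## Other disconnections considered

Alternative 1: The first plan to come to mind cuts O1–C2 and C4–H one after the other on a regiochemically locked, protected series.
- Forward: Claisen–Schmidt condensation to the 6'-O-protected chalcone A1, oxa-Michael closure under a chiral catalyst to the (2S)-flavanone A2, hydride reduction to the flavan-4-ol A3, Mitsunobu inversion at C4, and deprotection.
- Grounds for preferring the chosen plan:
  - The two ortho hydroxyls of 3 must first be told apart by a protection that has only a weak steric bias.
  - Enantioselective closure of a 6'-oxygenated 2'-hydroxychalcone has no dependable catalyst, and A2 can racemise through its chalcone.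
  - Small hydrides add axially, so A3 is 2,4-cis and C4 needs a separate inversion at a trioxygenated benzylic centre that ionises easily (loss of stereospecificity, elimination).
  - Acetal protecting groups must leave under acid that 9 does not tolerate.
  - The plan needs at least eight steps against three, and each of the three problems is solved by its own reagent.

Alternative 2: Cut O1–C2 and C3–C4, forming ring C by an inverse-demand hetero-Diels–Alder reaction.
- Forward: an ortho-quinone methide-type oxocarbenium ion, generated from salicylaldehyde A4 and an alcohol component under a chiral Brønsted acid, is trapped by a para-oxygenated styrene in a three-component operation to give the 4-alkoxyflavan A5.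
- Grounds for preferring the chosen plan:
  - The endo transition state places the 4-alkoxy group cis to the 2-aryl group, the wrong relative configuration.
  - Turning C4–OMe into C4–OH with epimerisation requires acid ionisation at C4, the very process that destroys such flavans (attack by C6 of a second molecule, flav-3-ene formation).
  - A4 again needs its two ortho oxygens differentiated beforehand, so the regiochemical problem is only moved to an earlier stage.
  - The sequence is clearly longer.

Alternative 3: Cut the C4a–C5 bond of ring A and trace ring A back to a masked poly-β-carbonyl chain hung on a preformed ring C.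
- Forward: base-induced Claisen (Dieckmann-type) condensation of the dienolate of ester A6, followed by aromatisation to flavanone A7. The regiochemistry is written into the chain: prenyl on the carbon next to the ring C oxygen, the methyl enol ether becoming the 7-methoxy group, the ester carbonyl becoming C5–OH.
- Grounds for preferring the chosen plan:
  - A6 needs a long assembly (asymmetric construction of the dihydropyranone, chain extension, prenylation).
  - The base needed for the condensation can open the dihydropyranone or A7 by E1cB, which erodes C2 and, in A7, the regiochemistry just gained.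
  - C4 is untouched, so the cis/trans problem remains and must be solved as in Alternative 1.
  - It addresses one of three difficulties at more than three times the step count.

Key step: step 3

Remark on the chemistry: the SMILES is read as (2S,4R), that is 2,4-trans (aryl on C2 and hydroxyl on C4 on opposite faces of ring C); the ketoreductase of step 3 is assumed to be selected by screening NADPH-dependent short-chain dehydrogenases with flavanone 4-reductase activity; 1, 2 and 4 are catalogue compounds.

## Steps

Step 1
Reactants: 1 1-(2,6-dihydroxy-4-methoxyphenyl)ethan-1-one; 2 1-bromo-3-methylbut-2-ene (prenyl bromide)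
Product: 3 1-[2,6-dihydroxy-4-methoxy-3-(3-methylbut-2-en-1-yl)phenyl]ethan-1-one
Conditions: 10% aq. KOH, 2 (1.0 equiv, slow addition), 0 °C to rt
Reagents that add atoms: none
Why: C-allylation of an ambident phenoxide (phenolate C-prenylation): in water the oxygen is solvated and the soft allylic bromide is attacked by the ring carbon between the phenoxide and the methoxy group. The two free ring positions of 1 are related by symmetry, so only one mono-C-prenyl compound can form.

Step 2
Reactants: 3 1-[2,6-dihydroxy-4-methoxy-3-(3-methylbut-2-en-1-yl)phenyl]ethan-1-one; 4 4-hydroxybenzaldehyde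
Product: 5 (2E)-1-[2,6-dihydroxy-4-methoxy-3-(3-methylbut-2-en-1-yl)phenyl]-3-(4-hydroxyphenyl)prop-2-en-1-one
Conditions: LiN(SiMe3)2 (6 equiv), THF, −78 °C to rt; then 1 M HCl
Reagents that add atoms: none
Why: Claisen–Schmidt (crossed aldol) condensation run on the lithium polyanion: the excess base ionises the three phenols and forms the methyl ketone enolate, which adds to the non-enolisable aldehyde 4, and the aldolate eliminates (E1cB) on warming and acidification to the conjugated E-enone. Partial closure of 5 to 6, 7 and 8 during work-up is harmless, because all of them enter step 3 as one pool.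

Step 3
Reactants: 5 (2E)-1-[2,6-dihydroxy-4-methoxy-3-(3-methylbut-2-en-1-yl)phenyl]-3-(4-hydroxyphenyl)prop-2-en-1-one
Product: 9 (2S,4R)-2-(4-hydroxyphenyl)-7-methoxy-8-(3-methylbut-2-en-1-yl)-3,4-dihydro-2H-chromene-4,5-diol, via racemic 6-prenylflavanone 6 (not isolated), via (2R)-8-prenylflavanone 7 (not isolated), via (2S)-8-prenylflavanone 8 (not isolated)
Conditions: ketoreductase (NADPH-dependent short-chain dehydrogenase with flavanone 4-reductase activity), NADP+ (cat.), glucose dehydrogenase, D-glucose (2 equiv), aq. KHCO3/K2CO3 buffer pH 9.0 (pH-stat, KOH), DMSO (10% v/v), 35 °C, N2; work-up at pH 7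
Reagents that add atoms: none
Why: Proposed new method: at pH 9 either ortho-phenoxide of 5 adds reversibly to the enone β-carbon (intramolecular oxa-Michael addition, 6-endo-trig, closing ring C through O1–C2), so 5, 6, 7 and 8 form one interconverting pool; the ring opening is an E1cB process that needs the C4 carbonyl and is helped by the 4'-phenoxide (para-quinone methide push). The ketoreductase, a short-chain dehydrogenase of the flavanone/dihydroflavonol 4-reductase type, is expected to accept only 8 and to transfer the NADPH hydride to the Si face of C4, on the side of the 2-aryl group, so that the hydroxyl ends up 4R and trans to the aryl group. C2 is therefore set by enzyme selection among equilibrating ring-closed forms (dynamic kinetic resolution), and C4 by the fixed cofactor–substrate geometry in the active site, which overrides the axial attack that small hydride reagents prefer and that would give the cis alcohol. Because 9 has no carbonyl group, the E1cB opening is shut off, 9 no longer exchanges at this pH, and the whole pool should drain into it. Three selectivities are needed: 2S over 2R and Si over Re follow the native course of this enzyme family, which reduces (2S)-flavanones and (2R,3R)-dihydroflavonols to alcohols with the 4-hydroxyl trans to the 2-aryl group. The third, 8-prenyl over 6-prenyl, is secured by the substrate in that the prenyl group of 6 flanks the 5-OH/C4=O chelate that has to lie against the catalytic serine–tyrosine–lysine triad, while in 8 it sits on the remote O1 edge; this has to be confirmed by screening. Closest known reaction types: ketoreductase-catalysed dynamic reductive kinetic resolution of ketones that carry a base-labile stereocentre, the flavanone 4-reductase reaction, and the base-mediated chalcone–flavanone interconversion.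

## Compound list

1 | 1-(2,6-dihydroxy-4-methoxyphenyl)ethan-1-one | CC(=O)c1c(O)cc(OC)cc1O | starting material
2 | 1-bromo-3-methylbut-2-ene (prenyl bromide) | CC(C)=CCBr | starting material
3 | 1-[2,6-dihydroxy-4-methoxy-3-(3-methylbut-2-en-1-yl)phenyl]ethan-1-one | CC(=O)c1c(O)cc(OC)c(CC=C(C)C)c1O | intermediate
4 | 4-hydroxybenzaldehyde | O=Cc1ccc(O)cc1 | starting material
5 | (2E)-1-[2,6-dihydroxy-4-methoxy-3-(3-methylbut-2-en-1-yl)phenyl]-3-(4-hydroxyphenyl)prop-2-en-1-one | COc1cc(O)c(C(=O)/C=C/c2ccc(O)cc2)c(O)c1CC=C(C)C | intermediate
6 | racemic (2RS)-5-hydroxy-2-(4-hydroxyphenyl)-7-methoxy-6-(3-methylbut-2-en-1-yl)-2,3-dihydro-4H-chromen-4-one (both enantiomers, not isolated) | COc1cc2OC(c3ccc(O)cc3)CC(=O)c2c(O)c1CC=C(C)C | intermediate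
7 | (2R)-5-hydroxy-2-(4-hydroxyphenyl)-7-methoxy-8-(3-methylbut-2-en-1-yl)-2,3-dihydro-4H-chromen-4-one (not isolated) | COc1cc(O)c2c(c1CC=C(C)C)O[C@@H](c1ccc(O)cc1)CC2=O | intermediate
8 | (2S)-5-hydroxy-2-(4-hydroxyphenyl)-7-methoxy-8-(3-methylbut-2-en-1-yl)-2,3-dihydro-4H-chromen-4-one (not isolated) | COc1cc(O)c2c(c1CC=C(C)C)O[C@H](c1ccc(O)cc1)CC2=O | intermediate
9 | (2S,4R)-2-(4-hydroxyphenyl)-7-methoxy-8-(3-methylbut-2-en-1-yl)-3,4-dihydro-2H-chromene-4,5-diol | COc1cc(O)c2c(c1CC=C(C)C)O[C@H](c1ccc(O)cc1)C[C@H]2O | target

## Step count and least certain steps

Total step count: 3. Longest linear sequence: 3 steps (1 to 3 to 5 to 9).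

**Step 3 (key step, carries the label "Proposed new method:").** Three processes may fail:
- Incomplete discrimination by the enzyme between the 8-prenyl and the 6-prenyl series, so that reduction of the wrong constitutional isomer competes; nothing but the shape of the active site separates the two.
- Ring opening of 6 and 7 too slow at a pH the enzyme survives, so that the reaction stalls as a plain kinetic resolution.
- Oxidative loss of the phenoxides, or slow epimerisation of 9 at C2 through the 4'-phenoxide, on long exposure to pH 9.

Fallback with known chemistry, setting out from 5 and coming back at 9. 5 is cyclised under buffered conditions (NaOAc, EtOH, reflux) to the mixture of 6 and the racemate of 7 and 8. Chromatography on silica separates the two constitutional isomers (6 is returned to the equilibration), and preparative HPLC on a polysaccharide chiral stationary phase gives 8. Silylation of both phenols (triisopropylsilyl triflate, 2,6-lutidine, CH2Cl2) gives the (2S)-bis(triisopropylsilyl) flavanone F1. NaBH4 with CeCl3·7H2O in MeOH–THF at −20 °C adds hydride axially to give the 2,4-cis alcohol F2. A Mitsunobu reaction (4-nitrobenzoic acid, PPh3, diisopropyl azodicarboxylate, THF, 0 °C) inverts C4 to the (4R)-4-nitrobenzoate F3. K2CO3 in MeOH cleaves the ester to the trans alcohol F4, and Bu4NF buffered with AcOH removes both silyl groups to give 9. Here regiochemistry and C2 are settled by separation, and C4 by substrate-controlled reduction plus inversion.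

**Step 1.** Over-alkylation (a second C-prenyl group on the remaining ring position) and O-alkylation may compete, because the phenoxide of 3 is as nucleophilic as that of 1 and the phenoxide is ambident.

Fallback, setting out from 1 and coming back at 3. O-alkylation of one hydroxyl (2, K2CO3, acetone, reflux) gives the mono prenyl ether F5, a single compound by symmetry. Heating in N,N-diethylaniline at about 200 °C then moves the prenyl group by a para-Claisen–Cope sequence (two consecutive [3,3] shifts) to the ring carbon para to the ether oxygen, which is the position between the hydroxyl and the methoxy group, and gives 3.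

**Step 2.** The aldol addition may stall, because the aldehyde is deactivated as its phenoxide and the lithium polyanion of 3 is poorly soluble; retro-aldol cleavage on work-up is a further loss.

Fallback, setting out from 3 and coming back at 5. Both phenols of 3 are protected (chloromethyl methyl ether, NaH, DMF) to give the bis(methoxymethyl) ether F6. Claisen–Schmidt condensation with commercial 4-(methoxymethoxy)benzaldehyde (KOH, EtOH–H2O, rt) gives the tris(methoxymethyl) chalcone F7. Mild acid (3 M HCl, MeOH, 40 °C) removes the three acetals to give 5, possibly with 6, 7 and 8, which serve step 3 equally.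

## Further compounds

F1 | step 3 | (2S)-7-methoxy-8-(3-methylbut-2-en-1-yl)-5-(triisopropylsilyloxy)-2-[4-(triisopropylsilyloxy)phenyl]-2,3-dihydro-4H-chromen-4-one | COc1cc(O[Si](C(C)C)(C(C)C)C(C)C)c2c(c1CC=C(C)C)O[C@H](c1ccc(O[Si](C(C)C)(C(C)C)C(C)C)cc1)CC2=O
F2 | step 3 | (2S,4S)-7-methoxy-8-(3-methylbut-2-en-1-yl)-5-(triisopropylsilyloxy)-2-[4-(triisopropylsilyloxy)phenyl]-3,4-dihydro-2H-chromen-4-ol | COc1cc(O[Si](C(C)C)(C(C)C)C(C)C)c2c(c1CC=C(C)C)O[C@H](c1ccc(O[Si](C(C)C)(C(C)C)C(C)C)cc1)C[C@@H]2O
F3 | step 3 | (2S,4R)-7-methoxy-8-(3-methylbut-2-en-1-yl)-5-(triisopropylsilyloxy)-2-[4-(triisopropylsilyloxy)phenyl]-3,4-dihydro-2H-chromen-4-yl 4-nitrobenzoate | COc1cc(O[Si](C(C)C)(C(C)C)C(C)C)c2c(c1CC=C(C)C)O[C@H](c1ccc(O[Si](C(C)C)(C(C)C)C(C)C)cc1)C[C@H]2OC(=O)c1ccc(cc1)[N+](=O)[O-]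
F4 | step 3 | (2S,4R)-7-methoxy-8-(3-methylbut-2-en-1-yl)-5-(triisopropylsilyloxy)-2-[4-(triisopropylsilyloxy)phenyl]-3,4-dihydro-2H-chromen-4-ol | COc1cc(O[Si](C(C)C)(C(C)C)C(C)C)c2c(c1CC=C(C)C)O[C@H](c1ccc(O[Si](C(C)C)(C(C)C)C(C)C)cc1)C[C@H]2O
F5 | step 1 | 1-[2-hydroxy-4-methoxy-6-(3-methylbut-2-en-1-yloxy)phenyl]ethan-1-one | CC(=O)c1c(O)cc(OC)cc1OCC=C(C)C
F6 | step 2 | 1-[4-methoxy-2,6-bis(methoxymethoxy)-3-(3-methylbut-2-en-1-yl)phenyl]ethan-1-one | CC(=O)c1c(OCOC)cc(OC)c(CC=C(C)C)c1OCOC
F7 | step 2 | (2E)-1-[4-methoxy-2,6-bis(methoxymethoxy)-3-(3-methylbut-2-en-1-yl)phenyl]-3-[4-(methoxymethoxy)phenyl]prop-2-en-1-one | COCOc1ccc(/C=C/C(=O)c2c(OCOC)cc(OC)c(CC=C(C)C)c2OCOC)cc1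
A1 | alternative 1 | (2E)-1-[2-hydroxy-4-methoxy-6-(methoxymethoxy)-3-(3-methylbut-2-en-1-yl)phenyl]-3-[4-(methoxymethoxy)phenyl]prop-2-en-1-one | COCOc1ccc(/C=C/C(=O)c2c(OCOC)cc(OC)c(CC=C(C)C)c2O)cc1
A2 | alternative 1 | (2S)-7-methoxy-5-(methoxymethoxy)-2-[4-(methoxymethoxy)phenyl]-8-(3-methylbut-2-en-1-yl)-2,3-dihydro-4H-chromen-4-one | COCOc1ccc([C@@H]2CC(=O)c3c(OCOC)cc(OC)c(CC=C(C)C)c3O2)cc1
A3 | alternative 1 | (2S,4S)-7-methoxy-5-(methoxymethoxy)-2-[4-(methoxymethoxy)phenyl]-8-(3-methylbut-2-en-1-yl)-3,4-dihydro-2H-chromen-4-ol | COCOc1ccc([C@@H]2C[C@H](O)c3c(OCOC)cc(OC)c(CC=C(C)C)c3O2)cc1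
A4 | alternative 2 | 2-hydroxy-4-methoxy-6-(methoxymethoxy)-3-(3-methylbut-2-en-1-yl)benzaldehyde | COCOc1cc(OC)c(CC=C(C)C)c(O)c1C=O
A5 | alternative 2 | (2S,4S)-2-[4-(tert-butyldimethylsilyloxy)phenyl]-4,7-dimethoxy-5-(methoxymethoxy)-8-(3-methylbut-2-en-1-yl)-3,4-dihydro-2H-chromene | COCOc1cc(OC)c(CC=C(C)C)c2O[C@H](c3ccc(O[Si](C)(C)C(C)(C)C)cc3)C[C@H](OC)c12
A6 | alternative 3 | methyl (2E)-4-{(2S)-2-[4-(tert-butyldimethylsilyloxy)phenyl]-4-oxo-3,4-dihydro-2H-pyran-6-yl}-3-methoxy-7-methylocta-2,6-dienoate (mixture of epimers at C4 of the chain) | C1[C@H](OC(=CC1=O)C(CC=C(C)C)/C(OC)=C\C(=O)OC)c1ccc(O[Si](C)(C)C(C)(C)C)cc1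
A7 | alternative 3 | (2S)-2-[4-(tert-butyldimethylsilyloxy)phenyl]-5-hydroxy-7-methoxy-8-(3-methylbut-2-en-1-yl)-2,3-dihydro-4H-chromen-4-one | COc1cc(O)c2c(c1CC=C(C)C)O[C@H](c1ccc(O[Si](C)(C)C(C)(C)C)cc1)CC2=O
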